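**Plan**

- Retrosynthesis: the C7–C8 bond is cut first. This opens the γ-lactone and the ten-membered carbocycle together and leads to the 13-membered β-keto macrolactone 31 (C8 ketone, C7 methylene). Then the C19–O7 ester bond (acylketene), C8–C17 (Reformatsky), the C8/C9 oxygens (from a vinyl group), and C1–C2 with C9–C10 (conjugate addition–aldol) are cut, giving enone 6 from (S)-linalool and aldehyde 11 from nerol.
- Forward: cyclohexenone 6 (ring C1, C10–C14) is made first; a three-component coupling puts the vinyl group on C10 and the C2–C7 chain on C1; C14, C2, C9 and C8 are adjusted; the β-keto ester is lactonized to the 13-membered ring 31; a photochemical ring contraction then closes the ten-membered ring and the γ-lactone in one event; C17 equilibration and desilylation finish the route.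
- Enabling feature: the 8-hydroxy-γ-lactone (O–C7–C8(OH)–C17–C19) is the product pattern of δ-hydrogen abstraction by the ketone of a β-keto ester. In 31 the C7–H bond is allylic to C5=C6 and α to the ester oxygen, and the C8 ketone has no γ-hydrogen because C1 and C11 are quaternary.
- Stereochemistry: C11 from (S)-linalool; C10 by alkoxide-directed vinyl addition; C1 and C2 in the aldol; C14 by Evans–Tishchenko reduction (which also places the acetate on O2); C9 by catalyst-controlled diboration; C7 and C8 in the key step; C17 by thermodynamic epimerization; the (Z)-C5=C6 alkene from nerol.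

Key step: step 17

Remark: locants are briarane locants (C1–C20); (S)-(+)-linalool of high enantiomeric purity is assumed to be commercially available; compounds 27–33 are carried as epimer mixtures at C17 (27 also at C8), and these centres are fixed later.

**Route**

Step 1
Reactants: 1 (S)-linalool
Product: 2 (5S)-5-ethenyl-5-methyloxolan-2-ol (lactol)
Conditions: O3 (1.0 equiv), CH2Cl2/MeOH, −78 °C; then Me2S, −78 °C to rt
Reagents that add atoms: ozone, [O-][O+]=O
Why: Chemoselective ozonolysis: ozone should cleave the electron-rich trisubstituted alkene much faster than the vinyl group next to the tertiary carbinol, and the 4-hydroxy aldehyde closes to the lactol; C11 comes unchanged from the chiral pool.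

Step 2
Reactants: 2 lactol; 3 isopropenylmagnesium bromide
Product: 4 (6S)-2,6-dimethylocta-1,7-diene-3,6-diol
Conditions: 3 (3 equiv), THF, 0 °C to rt; aq. NH4Cl
Reagents that add atoms: isopropenylmagnesium bromide (3), CC(=C)[Mg]Br
Why: Grignard addition to the open hydroxy-aldehyde form of the lactol; the new carbinol (future C14) forms as both epimers, which does not matter because it is oxidized in step 4.

Step 3
Reactants: 4 diene diol
Product: 5 (4S)-2,4-dimethylcyclohex-2-ene-1,4-diol
Conditions: second-generation Grubbs catalyst RuCl2(=CHPh)(PCy3)(H2IMes) (2 mol%), CH2Cl2 (0.02 M), 40 °C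
Reagents that add atoms: none
Why: Ring-closing metathesis of the monosubstituted and the 1,1-disubstituted alkene should close the six-membered ring as the trisubstituted C1=C10 cyclohexene with loss of ethylene.

Step 4
Reactants: 5 cyclohexenediol
Product: 6 (4S)-4-hydroxy-2,4-dimethylcyclohex-2-en-1-one
Conditions: MnO2 (activated, excess), CH2Cl2, rt
Reagents that add atoms: none
Why: Allylic oxidation with MnO2 should convert only the secondary allylic alcohol and leave the tertiary alcohol, so both C14 epimers converge to one enone.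

Step 5
Reactants: 7 nerol; 8 4-methoxybenzyl chloride
Product: 9 neryl 4-methoxybenzyl (PMB) ether
Conditions: NaH, Bu4NI (cat.), THF/DMF, 0 °C to rt
Reagents that add atoms: 4-methoxybenzyl chloride (8), COc1ccc(CCl)cc1
Why: Williamson ether synthesis on the primary allylic alkoxide; the (Z)-alkene is not touched.

Step 6
Reactants: 9 neryl PMB ether
Product: 11 (Z)-6-[(4-methoxybenzyl)oxy]-4-methylhex-4-enal, via epoxide 10 (not isolated)
Conditions: mCPBA (1.05 equiv), CH2Cl2, −20 °C; then H5IO6, THF/H2O, 0 °C
Reagents that add atoms: mCPBA, OOC(=O)c1cccc(Cl)c1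
Why: Peracid epoxidation should occur at the remote, more electron-rich alkene (the other is deactivated by the allylic oxygen), and periodic acid cleavage of the epoxide gives the C2 aldehyde with the (Z)-C5=C6 alkene intact.

Step 7
Reactants: 6 enone; 12 vinylmagnesium bromide; 11 aldehyde
Product: 14 β-hydroxy ketone (C1–C2 aldol adduct), via magnesium enolate 13 (not isolated)
Conditions: 12 (2.1 equiv), THF, −78 to −20 °C; then 11 (1.2 equiv), −78 °C; AcOH quench at −78 °C
Reagents that add atoms: vinylmagnesium bromide (12), C=C[Mg]Br; aldehyde 11, O=CCC/C(C)=C\COCc1ccc(OC)cc1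
Why: Alkoxide-directed conjugate addition followed by aldol reaction: the bromomagnesium alkoxide at C11 should deliver the vinyl group to C10 on its own face, the tetrasubstituted magnesium enolate should add to 11 anti to the new vinyl group, and the closed Zimmerman–Traxler transition state of the ring-fixed enolate should place the C2 hydroxyl syn to the C1 methyl group, which sets C10, C1 and C2.

Step 8
Reactants: 14 β-hydroxy ketone; 15 acetaldehyde
Product: 16 2-O-acetyl anti-2,14-diol
Conditions: 15 (10 equiv), SmI2 (0.3 equiv), THF, −10 °C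
Reagents that add atoms: acetaldehyde (15), CC=O
Why: Evans–Tishchenko reduction: the hemiacetal of the C2 hydroxyl with acetaldehyde should deliver hydride to C14 through a samarium-bridged chair fused diequatorially to the cyclohexanone, which gives the axial C14 alcohol anti to O2 and leaves the acetyl group on O2.

Step 9
Reactants: 16 hydroxy acetate; 17 triethylsilyl trifluoromethanesulfonate
Product: 18 11,14-bis(triethylsilyl) ether
Conditions: 17 (3 equiv), 2,6-lutidine, CH2Cl2, −78 to 0 °C
Reagents that add atoms: triethylsilyl trifluoromethanesulfonate (17), CC[Si](CC)(CC)OS(=O)(=O)C(F)(F)F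
Why: Silylation of the secondary and the tertiary alcohol with a silyl triflate; both must be capped so that neither can form a hemiketal with the later C8 ketone or trap the acylketene.

Step 10
Reactants: 18 vinyl compound; 19 bis(pinacolato)diboron
Product: 21 8,9-diol, via bis(boronate) 20 (not isolated)
Conditions: 19, Pt(dba)3 (3 mol%), TADDOL-derived phenylphosphonite ligand (6 mol%; the enantiomer that gives (S)-1,2-diols from 1-alkenes), THF, 60 °C; then NaBO3·4H2O, THF/H2O, rt
Reagents that add atoms: bis(pinacolato)diboron (19), CC1(C)OB(OC1(C)C)B1OC(C)(C)C(C)(C)O1 (boron stays only in 20); sodium perborate, [Na+].[Na+].O[B-]1(O)OO[B-](O)(O)OO1 (the two oxygen atoms)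
Why: Platinum-catalysed enantioselective diboration of the terminal alkene followed by oxidation with retention; the (Z)-trisubstituted alkene should not react, and C9 is set by the ligand (catalyst control).

Step 11
Reactants: 21 diol; 22 trimethyl orthoacetate
Product: 24 9-acetate with free C8 hydroxyl, via cyclic orthoester 23 (not isolated)
Conditions: 22, PPTS (cat.), CH2Cl2, rt; then AcOH/H2O (4:1), 0 °C
Reagents that add atoms: trimethyl orthoacetate (22), CC(OC)(OC)OC; water, O
Why: Cyclic orthoester formation and kinetic acid hydrolysis should leave the acetate on the secondary C9 oxygen and free the primary C8 hydroxyl.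

Step 12
Reactants: 24 primary alcohol
Product: 25 α-acetoxy aldehyde
Conditions: Dess–Martin periodinane, NaHCO3, CH2Cl2, 0 °C
Reagents that add atoms: none
Why: Dess–Martin oxidation under buffered conditions should give the C8 aldehyde without epimerization at C9 or acetyl migration.

Step 13
Reactants: 25 aldehyde; 26 tert-butyl 2-bromopropanoate
Product: 27 β-hydroxy ester
Conditions: 26, Zn (activated), THF, 0 °C to rt; aq. NH4Cl
Reagents that add atoms: tert-butyl 2-bromopropanoate (26), CC(Br)C(=O)OC(C)(C)C
Why: Reformatsky reaction forms C8–C17 under neutral conditions; the new centres at C8 and C17 do not matter here (C8 is oxidized next, C17 is set in step 18).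

Step 14
Reactants: 27 β-hydroxy ester
Product: 28 β-keto ester
Conditions: Dess–Martin periodinane, NaHCO3, CH2Cl2, rt
Reagents that add atoms: none
Why: Dess–Martin oxidation of the secondary alcohol gives the C8 ketone without base, so the C9 centre next to it is not put at risk.

Step 15
Reactants: 28 PMB ether
Product: 29 hydroxy β-keto ester
Conditions: DDQ, CH2Cl2/pH 7 buffer, 0 °C
Reagents that add atoms: none
Why: Oxidative cleavage of the PMB ether with DDQ frees the C7 hydroxyl and leaves silyl ethers, acetates and the alkene untouched.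

Step 16
Reactants: 29 hydroxy β-keto ester
Product: 31 13-membered β-keto lactone, via acylketene 30 (not isolated)
Conditions: toluene, 110 °C, slow addition (final 0.5 mM)
Reagents that add atoms: none
Why: Acylketene macrolactonization: thermal loss of tert-butanol from the β-keto ester should give acylketene 30, which at high dilution is trapped by the only free hydroxyl (O7) to close the 13-membered ring.

Step 17
Reactants: 31 13-membered β-keto lactone
Product: 33 8-hydroxy-γ-lactone on the ten-membered ring (C17 epimers), via biradical 32 (not isolated)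
Conditions: hν (λ > 300 nm, Pyrex filter), degassed C6H6/t-BuOH (9:1), 1 mM, 15 °C
Reagents that add atoms: none
Why: Proposed new method: n→π* excitation of the C8 ketone should be followed by 1,6-hydrogen transfer from C7 (a C–H bond that is allylic to C5=C6 and α to the lactone oxygen; seven-membered transition state through the s-cis ester conformer) to give 1,5-biradical 32, which recombines at C7–C8 (Norrish–Yang photocyclization). The closest known reaction type is the Norrish–Yang cyclization of acyclic β-oxo esters to 3-hydroxy-γ-lactones by δ-hydrogen abstraction; a transannular version that contracts a macrocyclic β-keto lactone has not been shown. The γ-lactone (O, C7, C8, C17, C19) closes by recombination of the 1,5-biradical, and because both radical centres lie in the 13-membered ring the same bond contracts that ring to the ten-membered carbocycle (C1–C10) in a transannular closure. At C7 and C8 the two carbocycle bonds (C7–C6 and C8–C9) should end trans on the lactone, since this keeps the C6–C7–C8–C9 torsion staggered in the forming ten-membered ring, and of the two trans modes the one that puts the small C9–H, not the C9 acetate, between the two lactone bonds at C8 is expected, which is the 7S,8S arrangement relative to the fixed C9 and C10. The step needs abstraction at C7 over the other δ-hydrogens and over α-cleavage (secured by the weak, doubly activated C7–H bond; γ-hydrogens are absent because C1 and C11 are quaternary and the γ-atom on the ester side is oxygen), coupling of the allyl radical at C7 and not at C5 (five- against seven-membered ring), and retention of the (Z)-C5=C6 geometry (the allyl radical should not rotate within the biradical lifetime, and λ > 300 nm excites only the ketone). C17 is not controlled here and is set in step 18.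

Step 18
Reactants: 33 lactone (C17 epimers)
Product: 34 11,14-bis(triethylsilyl) derivative of the target
Conditions: DBU (1 equiv), toluene, 70 °C
Reagents that add atoms: none
Why: Base-mediated epimerization through the lactone enolate: thermodynamic control should favour the epimer with the C18 methyl group trans to the bulky C9 substituent and cis to the C8 hydroxyl (17R); C17 is the only acidic stereocentre.

Step 19
Reactants: 34 bis(triethylsilyl) ether
Product: 35 target
Conditions: HF·pyridine, pyridine/THF, 0 °C to rt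
Reagents that add atoms: none
Why: Fluoride-mediated cleavage of both triethylsilyl ethers under buffered acidic conditions should leave the two acetates and the β-hydroxy lactone intact.

**Compound list**

1 | (S)-(+)-linalool, (3S)-3,7-dimethylocta-1,6-dien-3-ol | C=C[C@@](C)(O)CCC=C(C)C | starting material
2 | (5S)-5-ethenyl-5-methyloxolan-2-ol (anomer mixture) | OC1CC[C@@](C)(C=C)O1 | intermediate
3 | isopropenylmagnesium bromide | CC(=C)[Mg]Br | starting material
4 | (6S)-2,6-dimethylocta-1,7-diene-3,6-diol (C3 epimers) | C=C[C@@](C)(O)CCC(O)C(C)=C | intermediate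
5 | (4S)-2,4-dimethylcyclohex-2-ene-1,4-diol (C1 epimers) | OC1CC[C@](C)(O)C=C1C | intermediate
6 | (4S)-4-hydroxy-2,4-dimethylcyclohex-2-en-1-one | O=C1CC[C@](C)(O)C=C1C | intermediate
7 | nerol | CC(C)=CCC/C(C)=C\CO | starting material
8 | 4-methoxybenzyl chloride | COc1ccc(CCl)cc1 | starting material
9 | neryl 4-methoxybenzyl ether | CC(C)=CCC/C(C)=C\COCc1ccc(OC)cc1 | intermediate
10 | 6,7-epoxide of 9 (racemic at the epoxide) | CC1(C)OC1CC/C(C)=C\COCc1ccc(OC)cc1 | intermediate (not isolated)
11 | (Z)-6-[(4-methoxybenzyl)oxy]-4-methylhex-4-enal | O=CCC/C(C)=C\COCc1ccc(OC)cc1 | intermediate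
12 | vinylmagnesium bromide | C=C[Mg]Br | starting material
13 | bis(bromomagnesium) alkoxide enolate (vinyl at C10 cis to O11) | C=C[C@@H]1C(C)=C(O[Mg]Br)CC[C@]1(C)O[Mg]Br | intermediate (not isolated)
14 | β-hydroxy ketone: C14 ketone, C1 quaternary (methyl and C2 chain, chain trans to the C10 vinyl), free C2 and C11 hydroxyls, C7 PMB ether | O[C@@H](CC/C(C)=C\COCc1ccc(OC)cc1)[C@@]2(C)C(=O)CC[C@](C)(O)[C@@H]2C=C | intermediate
15 | acetaldehyde | CC=O | starting material
16 | 2-O-acetyl anti-2,14-diol (free C14 and C11 hydroxyls) | CC(=O)O[C@@H](CC/C(C)=C\COCc1ccc(OC)cc1)[C@@]2(C)[C@@H](O)CC[C@](C)(O)[C@@H]2C=C | intermediate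
17 | triethylsilyl trifluoromethanesulfonate | CC[Si](CC)(CC)OS(=O)(=O)C(F)(F)F | starting material
18 | 11,14-bis(triethylsilyl) ether of 16 | CC(=O)O[C@@H](CC/C(C)=C\COCc1ccc(OC)cc1)[C@@]2(C)[C@@H](O[Si](CC)(CC)CC)CC[C@](C)(O[Si](CC)(CC)CC)[C@@H]2C=C | intermediate
19 | bis(pinacolato)diboron | CC1(C)OB(OC1(C)C)B1OC(C)(C)C(C)(C)O1 | starting material
20 | 8,9-bis(pinacolboronate) | CC(=O)O[C@@H](CC/C(C)=C\COCc1ccc(OC)cc1)[C@@]2(C)[C@@H](O[Si](CC)(CC)CC)CC[C@](C)(O[Si](CC)(CC)CC)[C@@H]2[C@H](B3OC(C)(C)C(C)(C)O3)CB4OC(C)(C)C(C)(C)O4 | intermediate (not isolated)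
21 | 8,9-diol (9S) | CC(=O)O[C@@H](CC/C(C)=C\COCc1ccc(OC)cc1)[C@@]2(C)[C@@H](O[Si](CC)(CC)CC)CC[C@](C)(O[Si](CC)(CC)CC)[C@@H]2[C@H](O)CO | intermediate
22 | trimethyl orthoacetate | CC(OC)(OC)OC | starting material
23 | cyclic 8,9-orthoacetate (2-methoxy-2-methyl-1,3-dioxolane) | CC(=O)O[C@@H](CC/C(C)=C\COCc1ccc(OC)cc1)[C@@]2(C)[C@@H](O[Si](CC)(CC)CC)CC[C@](C)(O[Si](CC)(CC)CC)[C@@H]2[C@H]3COC(C)(OC)O3 | intermediate (not isolated)
24 | 2,9-diacetate with free C8 hydroxyl | CC(=O)O[C@@H](CC/C(C)=C\COCc1ccc(OC)cc1)[C@@]2(C)[C@@H](O[Si](CC)(CC)CC)CC[C@](C)(O[Si](CC)(CC)CC)[C@@H]2[C@H](OC(C)=O)CO | intermediate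
25 | C8 aldehyde (α-acetoxy aldehyde) | CC(=O)O[C@@H](CC/C(C)=C\COCc1ccc(OC)cc1)[C@@]2(C)[C@@H](O[Si](CC)(CC)CC)CC[C@](C)(O[Si](CC)(CC)CC)[C@@H]2[C@H](OC(C)=O)C=O | intermediate
26 | tert-butyl 2-bromopropanoate | CC(Br)C(=O)OC(C)(C)C | starting material
27 | β-hydroxy tert-butyl ester (epimers at C8 and C17) | CC(=O)O[C@@H](CC/C(C)=C\COCc1ccc(OC)cc1)[C@@]2(C)[C@@H](O[Si](CC)(CC)CC)CC[C@](C)(O[Si](CC)(CC)CC)[C@@H]2[C@H](OC(C)=O)C(O)C(C)C(=O)OC(C)(C)C | intermediate
28 | β-keto tert-butyl ester (C17 epimers) | CC(=O)O[C@@H](CC/C(C)=C\COCc1ccc(OC)cc1)[C@@]2(C)[C@@H](O[Si](CC)(CC)CC)CC[C@](C)(O[Si](CC)(CC)CC)[C@@H]2[C@H](OC(C)=O)C(=O)C(C)C(=O)OC(C)(C)C | intermediate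
29 | hydroxy β-keto ester (free C7 hydroxyl; C17 epimers) | CC(=O)O[C@@H](CC/C(C)=C\CO)[C@@]2(C)[C@@H](O[Si](CC)(CC)CC)CC[C@](C)(O[Si](CC)(CC)CC)[C@@H]2[C@H](OC(C)=O)C(=O)C(C)C(=O)OC(C)(C)C | intermediate
30 | acylketene | CC(=O)O[C@@H](CC/C(C)=C\CO)[C@@]2(C)[C@@H](O[Si](CC)(CC)CC)CC[C@](C)(O[Si](CC)(CC)CC)[C@@H]2[C@H](OC(C)=O)C(=O)C(C)=C=O | intermediate (not isolated)
31 | 13-membered β-keto lactone (C8 ketone, C7 methylene; C17 epimers interconverting through the enol) | CC(=O)O[C@H]1CC/C(C)=C\COC(=O)C(C)C(=O)[C@@H](OC(C)=O)[C@@H]2[C@]1(C)[C@@H](O[Si](CC)(CC)CC)CC[C@]2(C)O[Si](CC)(CC)CC | intermediate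
32 | 1,5-biradical (C7 allyl radical, C8 hydroxyalkyl radical) | CC(=O)O[C@H]1CC/C(C)=C\[CH]OC(=O)C(C)[C](O)[C@@H](OC(C)=O)[C@@H]2[C@]1(C)[C@@H](O[Si](CC)(CC)CC)CC[C@]2(C)O[Si](CC)(CC)CC | intermediate (not isolated)
33 | 11,14-bis(triethylsilyl) derivative of the target as C17 epimers | CC(=O)O[C@H]1CC/C(C)=C\[C@@H]2OC(=O)C(C)[C@@]2(O)[C@@H](OC(C)=O)[C@@H]3[C@]1(C)[C@@H](O[Si](CC)(CC)CC)CC[C@]3(C)O[Si](CC)(CC)CC | intermediate
34 | 11,14-bis(triethylsilyl) derivative of the target (17R) | CC(=O)O[C@H]1CC/C(C)=C\[C@@H]2OC(=O)[C@H](C)[C@@]2(O)[C@@H](OC(C)=O)[C@@H]3[C@]1(C)[C@@H](O[Si](CC)(CC)CC)CC[C@]3(C)O[Si](CC)(CC)CC | intermediate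
35 | target | CC(=O)O[C@H]1CC/C(C)=C\[C@@H]2OC(=O)[C@H](C)[C@@]2(O)[C@@H](OC(C)=O)[C@@H]2[C@]1(C)[C@@H](O)CC[C@]2(C)O | target

**Step count**

Total: 19 steps. Longest linear sequence: 17 steps (steps 1–4 and 7–19); steps 5–6 make the second fragment.

**Steps most likely to fail**

1. Step 17 (Proposed new method). What may go wrong: hydrogen abstraction at another δ-position or α-cleavage of the ketone, return of the hydrogen atom from the biradical to starting material, or poor facial selectivity at C7/C8 in the recombination. Fallback (known chemistry), from 28 back to 33: enolization with NaH and triflation with PhNTf2 should give the (Z)-enol triflate F1; DDQ removes the PMB group to give allylic alcohol F2, and MnO2 gives the (Z)-enal F3. Intramolecular Nozaki–Hiyama–Kishi coupling (CrCl2, catalytic NiCl2, DMSO/THF, high dilution) joins C8 to C7 by a polar route and closes the ten-membered ring as hydroxy ester F4, whose C7 hydroxyl lactonizes onto the cis tert-butyl ester (PPTS, warm toluene) to give butenolide F5. Nucleophilic epoxidation (t-BuOOH, DBU) should give the 8,17-epoxy lactone F6, and reductive opening of the C17–O bond with SmI2 in THF/MeOH gives 33 as C17 epimers, which re-enters the route at step 18.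

2. Step 7. What may go wrong: 1,2-addition or proton transfer competing with the directed 1,4-addition, and reversal of the magnesium aldolate (retro-aldol) at the new quaternary centre. Fallback, from 6 back to 14: the conjugate addition is run alone (12, THF) and the enolate is trapped with Me3SiCl/Et3N to give the bis(trimethylsilyl) compound F7 (silyl enol ether and tertiary silyl ether), which is isolated. A Lewis-acid Mukaiyama aldol reaction with 11 (BF3·OEt2, CH2Cl2, −78 °C), which is not reversible, should give the silyl-protected aldol F8, again by attack anti to the vinyl group, with C2 now set through an open transition state and therefore less securely. Citric acid in MeOH removes the tertiary trimethylsilyl ether to give 14.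

3. Step 10. What may go wrong: slow diboration of the very hindered vinyl group, or a substrate bias that opposes the ligand at C9. Fallback, from 18 back to 21: hydroboration with 9-BBN and oxidation with NaBO3 give primary alcohol F9, and Dess–Martin oxidation gives aldehyde F10. D-Proline-catalysed α-aminoxylation with nitrosobenzene (the proline enantiomer chosen for 9S) gives anilinoxy aldehyde F11, which is reduced in the same flask with NaBH4 to anilinoxy alcohol F12; cleavage of the N–O bond (CuSO4, MeOH) gives diol 21.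

**Further compounds**

F1 | step 17 | (Z)-enol triflate of 28 (triflate cis to the ester) | CC(=O)O[C@@H](CC/C(C)=C\COCc1ccc(OC)cc1)[C@@]2(C)[C@@H](O[Si](CC)(CC)CC)CC[C@](C)(O[Si](CC)(CC)CC)[C@@H]2[C@H](OC(C)=O)/C(OS(=O)(=O)C(F)(F)F)=C(\C)C(=O)OC(C)(C)C
F2 | step 17 | allylic alcohol (C7 hydroxyl) of the enol triflate | CC(=O)O[C@@H](CC/C(C)=C\CO)[C@@]2(C)[C@@H](O[Si](CC)(CC)CC)CC[C@](C)(O[Si](CC)(CC)CC)[C@@H]2[C@H](OC(C)=O)/C(OS(=O)(=O)C(F)(F)F)=C(\C)C(=O)OC(C)(C)C
F3 | step 17 | (Z)-enal (C7 aldehyde) of the enol triflate | CC(=O)O[C@@H](CC/C(C)=C\C=O)[C@@]2(C)[C@@H](O[Si](CC)(CC)CC)CC[C@](C)(O[Si](CC)(CC)CC)[C@@H]2[C@H](OC(C)=O)/C(OS(=O)(=O)C(F)(F)F)=C(\C)C(=O)OC(C)(C)C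
F4 | step 17 | ten-membered 7-hydroxy 8(17)-enoate tert-butyl ester | CC(=O)O[C@H]1CC/C(C)=C\[C@H](O)/C(=C(/C)C(=O)OC(C)(C)C)[C@@H](OC(C)=O)[C@@H]2[C@]1(C)[C@@H](O[Si](CC)(CC)CC)CC[C@]2(C)O[Si](CC)(CC)CC
F5 | step 17 | 8(17)-butenolide fused to the ten-membered ring | CC(=O)O[C@H]1CC/C(C)=C\[C@@H]2OC(=O)C(C)=C2[C@@H](OC(C)=O)[C@@H]3[C@]1(C)[C@@H](O[Si](CC)(CC)CC)CC[C@]3(C)O[Si](CC)(CC)CC
F6 | step 17 | 8,17-epoxy lactone | CC(=O)O[C@H]1CC/C(C)=C\[C@@H]2OC(=O)[C@]4(C)O[C@]24[C@@H](OC(C)=O)[C@@H]3[C@]1(C)[C@@H](O[Si](CC)(CC)CC)CC[C@]3(C)O[Si](CC)(CC)CC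
F7 | step 7 | bis(trimethylsilyl) compound (C14 silyl enol ether, C11 silyl ether) | C=C[C@@H]1C(C)=C(O[Si](C)(C)C)CC[C@]1(C)O[Si](C)(C)C
F8 | step 7 | 11-O-trimethylsilyl ether of 14 | O[C@@H](CC/C(C)=C\COCc1ccc(OC)cc1)[C@@]2(C)C(=O)CC[C@](C)(O[Si](C)(C)C)[C@@H]2C=C
F9 | step 10 | C8 primary alcohol (C9 methylene) | CC(=O)O[C@@H](CC/C(C)=C\COCc1ccc(OC)cc1)[C@@]2(C)[C@@H](O[Si](CC)(CC)CC)CC[C@](C)(O[Si](CC)(CC)CC)[C@@H]2CCO
F10 | step 10 | C8 aldehyde (C9 methylene) | CC(=O)O[C@@H](CC/C(C)=C\COCc1ccc(OC)cc1)[C@@]2(C)[C@@H](O[Si](CC)(CC)CC)CC[C@](C)(O[Si](CC)(CC)CC)[C@@H]2CC=O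
F11 | step 10 | 9-anilinoxy C8 aldehyde | CC(=O)O[C@@H](CC/C(C)=C\COCc1ccc(OC)cc1)[C@@]2(C)[C@@H](O[Si](CC)(CC)CC)CC[C@](C)(O[Si](CC)(CC)CC)[C@@H]2[C@H](ONc3ccccc3)C=O
F12 | step 10 | 9-anilinoxy C8 alcohol | CC(=O)O[C@@H](CC/C(C)=C\COCc1ccc(OC)cc1)[C@@]2(C)[C@@H](O[Si](CC)(CC)CC)CC[C@](C)(O[Si](CC)(CC)CC)[C@@H]2[C@H](ONc3ccccc3)CO
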